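**Retrosynthetic overview**
- The side-chain ketone is made last, from an E-alkene, by a regioselective Wacker-type oxidation (C–O bond at the alkene carbon remote from the stereocentre).
- The C8–C bond and the stereocentre come from an aromatic Claisen rearrangement of a galangin 7-O-allyl ether, which transfers chirality from a C–O to a C–C stereocentre.
- Key bond: the C7–O ether bond between galangin and an (R)-allylic alcohol, formed with inversion (Mitsunobu). It joins the two halves and carries all the stereochemical information.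
- The allylic alcohol comes from the diarylheptenone (CBS reduction), which comes from a β-ketophosphonate and dihydroconiferyl aldehyde (HWE).
- No ring is built: the chromone is bought as galangin, and both benzene rings come with the chain building blocks.

Assumption: methyl 3-(4-hydroxy-3-methoxyphenyl)propanoate, dimethyl (2-oxo-4-phenylbutyl)phosphonate and galangin are taken as inexpensive catalogue compounds, and the target is made and drawn as the open hydroxy ketone (it can equilibrate with its cyclic hemiketal).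

**Route**

Step 1
Reactants: 1 methyl 3-(4-hydroxy-3-methoxyphenyl)propanoate
Product: 2 3-(4-hydroxy-3-methoxyphenyl)propanal
Conditions: DIBAL-H (2.2 equiv), CH2Cl2, −78 °C; MeOH, then aq. Rochelle salt
Reagents that add atoms: none
Why: DIBAL-H partial ester reduction; the first equivalent is consumed by the phenol and the second gives a tetrahedral aluminium hemiacetal that is stable at −78 °C and releases the aldehyde only on work-up.

Step 2
Reactants: 2 3-(4-hydroxy-3-methoxyphenyl)propanal, 3 dimethyl (2-oxo-4-phenylbutyl)phosphonate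
Product: 4 (4E)-7-(4-hydroxy-3-methoxyphenyl)-1-phenylhept-4-en-3-one
Conditions: LiOH·H2O (2.2 equiv), THF, rt
Reagents that add atoms: none
Why: Horner–Wadsworth–Emmons olefination; the stabilised β-ketophosphonate anion gives the E-enone, the mild lithium base tolerates the enolisable aldehyde and the free phenol, and the phosphonate fixes the enone regiochemistry that a direct aldol of 4-phenylbutan-2-one would not.

Step 3
Reactants: 4 (4E)-7-(4-hydroxy-3-methoxyphenyl)-1-phenylhept-4-en-3-one
Product: 5 (3R,4E)-7-(4-hydroxy-3-methoxyphenyl)-1-phenylhept-4-en-3-ol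
Conditions: (S)-Me-CBS (20 mol%), catecholborane (1.8 equiv), toluene/CH2Cl2, −78 °C; MeOH, aq. work-up
Reagents that add atoms: none
Why: Corey–Bakshi–Shibata reduction; the E-alkenyl group acts as the large and the CH2CH2Ph chain as the small substituent, so the (S)-oxazaborolidine delivers hydride to the Si face and gives the (3R)-alcohol by clean 1,2-reduction, as for the same PhCH2CH2C(O)CH=CH motif in prostaglandin side chains.

Step 4
Reactants: 5 (3R,4E)-7-(4-hydroxy-3-methoxyphenyl)-1-phenylhept-4-en-3-ol, 6 galangin (3,5,7-trihydroxy-2-phenyl-4H-chromen-4-one, 1.5 equiv)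
Product: 7 3,5-dihydroxy-7-{[(3S,4E)-7-(4-hydroxy-3-methoxyphenyl)-1-phenylhept-4-en-3-yl]oxy}-2-phenyl-4H-chromen-4-one
Conditions: PPh3, DIAD (1.3 equiv each), THF, 0 °C to rt
Reagents that add atoms: none
Why: Mitsunobu etherification; the 7-OH is by far the most acidic hydroxyl present (vinylogous acid, pKa about 7, whereas 3-OH and 5-OH are hydrogen-bonded to C4=O and the guaiacol OH has pKa about 10), so its phenoxide alone displaces the oxyphosphonium of the secondary allylic alcohol by SN2 with inversion, (3R)-alcohol to (3S)-aryl ether.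

Step 5
Reactants: 7 3,5-dihydroxy-7-{[(3S,4E)-7-(4-hydroxy-3-methoxyphenyl)-1-phenylhept-4-en-3-yl]oxy}-2-phenyl-4H-chromen-4-one
Product: 9 3,5,7-trihydroxy-8-[(3R,4E)-1-(4-hydroxy-3-methoxyphenyl)-7-phenylhept-4-en-3-yl]-2-phenyl-4H-chromen-4-one, via ortho-dienone 8 (not isolated)
Conditions: PhNEt2, 150 °C, Ar, sealed tube
Reagents that add atoms: none
Why: Aromatic Claisen rearrangement ([3,3]-sigmatropic shift, then tautomerisation of the dienone); a chair transition state with the CH2CH2Ph group pseudo-equatorial moves the allyl unit suprafacially from O7 to C8, the position preferred by 7-allyloxyflavones, so the (3S) C–O stereocentre becomes the (3R) C–C stereocentre next to a new E-alkene.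

Step 6
Reactants: 9 3,5,7-trihydroxy-8-[(3R,4E)-1-(4-hydroxy-3-methoxyphenyl)-7-phenylhept-4-en-3-yl]-2-phenyl-4H-chromen-4-one
Product: 10 3,5,7-trihydroxy-8-[(3R)-1-(4-hydroxy-3-methoxyphenyl)-5-oxo-7-phenylheptan-3-yl]-2-phenyl-4H-chromen-4-one
Conditions: Pd(OAc)2 (10 mol%), 1,4-benzoquinone (1.2 equiv), HBF4 (0.3 M), DMA/MeCN/H2O (3.5:3.5:1), rt, Ar
Reagents that add atoms: water, O
Why: Proposed new method: chloride-free cationic Pd(II) binds the E-alkene and water adds anti to C5, the carbon remote from the stereocentre, because C5 is less hindered and carries positive charge better than C4, which sits next to the bulky, inductively withdrawing chromone-bearing C3; β-hydride elimination of the C5–H gives the enol and then the ketone, benzoquinone reoxidises Pd, and the stereocentre is not touched; the closest known reactions are the Tsuji–Wacker oxidation of internal alkenes under Pd(OAc)2/benzoquinone/strong-acid conditions, where an allylic or homoallylic withdrawing group steers oxygen to the distal carbon, and the Pd(II) oxidative cyclisation of 2-allylphenols; new here is an unprotected C-allylated flavonol with a free ortho-OH beside the alkene, where regiocontrol must come from the allylic aryl branch alone and the strongly acidic medium must keep the weakly nucleophilic 7-OH from cyclising.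

**Compound list**
1 | methyl 3-(4-hydroxy-3-methoxyphenyl)propanoate (methyl dihydroferulate) | COC(=O)CCc1ccc(O)c(OC)c1 | starting material
2 | 3-(4-hydroxy-3-methoxyphenyl)propanal | O=CCCc1ccc(O)c(OC)c1 | intermediate
3 | dimethyl (2-oxo-4-phenylbutyl)phosphonate | COP(=O)(OC)CC(=O)CCc1ccccc1 | starting material
4 | (4E)-7-(4-hydroxy-3-methoxyphenyl)-1-phenylhept-4-en-3-one | O=C(CCc1ccccc1)/C=C/CCc1ccc(O)c(OC)c1 | intermediate
5 | (3R,4E)-7-(4-hydroxy-3-methoxyphenyl)-1-phenylhept-4-en-3-ol | O[C@H](CCc1ccccc1)/C=C/CCc1ccc(O)c(OC)c1 | intermediate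
6 | galangin (3,5,7-trihydroxy-2-phenyl-4H-chromen-4-one) | O=c1c(O)c(-c2ccccc2)oc2cc(O)cc(O)c12 | starting material
7 | 3,5-dihydroxy-7-{[(3S,4E)-7-(4-hydroxy-3-methoxyphenyl)-1-phenylhept-4-en-3-yl]oxy}-2-phenyl-4H-chromen-4-one | O=c1c(O)c(-c2ccccc2)oc2cc(O[C@@H](CCc3ccccc3)/C=C/CCc3ccc(O)c(OC)c3)cc(O)c12 | intermediate
8 | ortho-dienone: (8R)-3,5-dihydroxy-8-[(3R,4E)-1-(4-hydroxy-3-methoxyphenyl)-7-phenylhept-4-en-3-yl]-2-phenyl-8H-chromene-4,7-dione (chair-derived, formed in the flask in step 5) | O=C1C=C(O)C2=C(OC(c3ccccc3)=C(O)C2=O)[C@H]1[C@H](CCc1ccc(O)c(OC)c1)/C=C/CCc1ccccc1 | intermediate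
9 | 3,5,7-trihydroxy-8-[(3R,4E)-1-(4-hydroxy-3-methoxyphenyl)-7-phenylhept-4-en-3-yl]-2-phenyl-4H-chromen-4-one | COc1cc(CC[C@H](/C=C/CCc2ccccc2)c2c(O)cc(O)c3c(=O)c(O)c(-c4ccccc4)oc23)ccc1O | intermediate
10 | 3,5,7-trihydroxy-8-[(3R)-1-(4-hydroxy-3-methoxyphenyl)-5-oxo-7-phenylheptan-3-yl]-2-phenyl-4H-chromen-4-one (CNP0164153.1) | COc1cc(CC[C@H](CC(=O)CCc2ccccc2)c2c(O)cc(O)c3c(=O)c(O)c(-c4ccccc4)oc23)ccc1O | target

**Step count and risks**

Total steps: 6. Longest linear sequence: 6 (1 → 2 → 4 → 5 → 7 → 9 → 10; 3 and 6 enter convergently).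

The three steps most likely to fail are steps 4, 5 and 6.

Step 4 (Mitsunobu). The risks are alkylation at 3-OH or at the guaiacol OH, SN2' attack giving the transposed ether, and erosion of ee. The fallback sets out from 6 and comes back at 7, using protecting groups instead of innate acidity to select the 7-OH. Peracetylation (Ac2O, pyridine) gives galangin 3,5,7-triacetate F1. Selective 7-O-deacetylation (PhSH, imidazole, NMP, 0 °C) gives galangin 3,5-diacetate F2. Mitsunobu reaction of F2 with 5 (PPh3, DIAD, THF) gives ether 7 3,5-diacetate F3. Methanolysis (K2CO3, MeOH, 0 °C) then gives 7.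

Step 5 (Claisen). The risks are attack at C6 instead of C8, and partial ionisation of the secondary allylic ether of this acidic phenol, which would lose chirality transfer or eliminate to a diene. A minor Z-alkene would carry the (3S) centre and must be removed by chromatography before step 6. The fallback sets out from 4 and 6 and comes back at 10. A chiral primary-amine salt (9-amino-9-deoxy-epi-cinchona alkaloid/TFA, 20 mol%, THF, rt) activates enone 4 as its iminium ion, and the vinylogous-acid carbon C8 of galangin adds in a Michael reaction of the asymmetric warfarin type. The quinine- or quinidine-derived catalyst that gives the (R)-product is chosen by screening, and any C6 isomer is separated. This fallback makes no new compound (none, F0).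

Step 6 (proposed Wacker oxidation). The risks are oxygen delivery to C4, 5-exo capture of the Pd–alkene complex by 7-OH, catalyst sequestration by the 3-hydroxy-4-keto chelate, and Pd–H isomerisation of the alkene towards C3. The fallback uses known chemistry, sets out from 9 and comes back at 10. Peracetylation (Ac2O, pyridine, DMAP) gives alkene 9 tetraacetate F4. Hydroboration with 9-BBN (THF, 60 °C) places boron on the alkene carbon remote from the branched C3 for steric reasons, and oxidation (H2O2, pH 7 buffer) gives C5-alcohol tetraacetate F5 as both C5 epimers. TPAP/NMO oxidation gives ketone 10 tetraacetate F6. Methanolysis (K2CO3, MeOH, 0 °C) then gives 10.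

**Further compounds**
F1 | step 4 | galangin 3,5,7-triacetate (4-oxo-2-phenyl-4H-chromene-3,5,7-triyl triacetate) | O=c1c(OC(C)=O)c(-c2ccccc2)oc2cc(OC(C)=O)cc(OC(C)=O)c12
F2 | step 4 | galangin 3,5-diacetate (7-hydroxy-4-oxo-2-phenyl-4H-chromene-3,5-diyl diacetate) | O=c1c(OC(C)=O)c(-c2ccccc2)oc2cc(O)cc(OC(C)=O)c12
F3 | step 4 | ether 7 3,5-diacetate (7-{[(3S,4E)-7-(4-hydroxy-3-methoxyphenyl)-1-phenylhept-4-en-3-yl]oxy}-4-oxo-2-phenyl-4H-chromene-3,5-diyl diacetate) | O=c1c(OC(C)=O)c(-c2ccccc2)oc2cc(O[C@@H](CCc3ccccc3)/C=C/CCc3ccc(O)c(OC)c3)cc(OC(C)=O)c12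
F0 | step 5 | none | none
F4 | step 6 | alkene 9 tetraacetate (3,5,7-tri-O-acetyl-8-[(3R,4E)-1-(4-acetoxy-3-methoxyphenyl)-7-phenylhept-4-en-3-yl]galangin) | COc1cc(CC[C@H](/C=C/CCc2ccccc2)c2c(OC(C)=O)cc(OC(C)=O)c3c(=O)c(OC(C)=O)c(-c4ccccc4)oc23)ccc1OC(C)=O
F5 | step 6 | C5-alcohol tetraacetate (3,5,7-tri-O-acetyl-8-[(3R)-1-(4-acetoxy-3-methoxyphenyl)-5-hydroxy-7-phenylheptan-3-yl]galangin, both C5 epimers) | COc1cc(CC[C@H](CC(O)CCc2ccccc2)c2c(OC(C)=O)cc(OC(C)=O)c3c(=O)c(OC(C)=O)c(-c4ccccc4)oc23)ccc1OC(C)=O
F6 | step 6 | ketone 10 tetraacetate (3,5,7-tri-O-acetyl-8-[(3R)-1-(4-acetoxy-3-methoxyphenyl)-5-oxo-7-phenylheptan-3-yl]galangin) | COc1cc(CC[C@H](CC(=O)CCc2ccccc2)c2c(OC(C)=O)cc(OC(C)=O)c3c(=O)c(OC(C)=O)c(-c4ccccc4)oc23)ccc1OC(C)=O
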